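**Remark on numbering.** Non-hydrogen atoms are numbered 1–27 in the order of the target SMILES (C1–C2 ethyl, C3, C4, O5, C6, O7, C8, C9, C10, C11, C12, C13, C14, C15, C16, C17, C18, O19, O20, N21, C22, C23, C24–C27). Ring A is the pyrrole, B the azepine, C the carbocycle, D the fused lactone and E the appended lactone. The same numbers are used for every intermediate.

## Structural features

The target (3R,4S,8R,10R,14S,16S,23R) is a pentacyclic pyrrole bis-lactone. A tetrasubstituted pyrrole (ring A: N21, C22, C11, C12, C13) shares N21–C22 with a saturated azepine (ring B, C23–C27) and C11–C22 with a six-membered carbocycle (ring C: C3, C4, C10, C11, C22, C23). A γ-lactone (ring D) is cis-fused to ring C at C4–C10, and a second γ-lactone (ring E) hangs from C13 through C14. Ring C carries four contiguous stereocentres, C23, C3, C4 and C10, on either side of the pyrrole bond C11–C22 (H-23/H-3 trans, H-3/H-4 trans, H-4/H-10 cis). C8 extends the row to five, with its methyl group on the concave face of the C/D bicycle (H-8 cis to H-10), where enolate methylation does not put it. C14 and C16 of ring E (methyl cis to the pyrrolyl group) are separated from the other five centres by the flat pyrrole and cannot be set by relay. Fragile points are the electron-rich pyrrole with its one free position C12, the pyrrolylic C14–O20 bond, the enolisable centres C8 and C16, and C10 whenever C4 is a carbonyl carbon. The main difficulty is the ring C stereotetrad in one absolute sense. The plan uses the fact that C11–C22 is the double bond a [4+2] reaction leaves behind: diene C23=C22–C11=C10 (N21 on C22) and dienophile C3=C4 give ring C and its four centres at once, and leave an enecarbamate on which ring A is then built.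

## Logic of the disconnections

**29 from 28.** The C8–H and C16–H bonds are cut, which leaves exocyclic C8=C9 and C16=C17 alkenes. In both lactones the hydrogen, not the methyl group, must arrive from the open face (the convex face of the C/D bicycle; the face of ring E away from C13). Hydrogenation delivers this and enolate methylation does not. Two stereocentres disappear in one operation. The forward step must spare the pyrrole and C14–O20 and must not move either alkene into its ring.

**28 from 24.** C8–C9 and C16–C17 are cut. Both lactones of 24 have a free α-CH2, so the two one-carbon units can go in together. 24 has five stereocentres and no α-substituents. The step needs double enolisation and a C1 electrophile that reacts at the enolates and not at C12.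

**24 from 22.** O20–C18 and C14–H are cut. C14 cannot be controlled from ring C, so it is given to a reagent-controlled ketone reduction. The C13 acyl group also makes 22 the most robust pyrrole of the route. Ring E and one stereocentre are removed. The reduction must tell apart the faces of a deactivated ketone, and the carbinol must lactonise without ionising.

**22 from 19 and 20.** N21–C13 and C12=C13 are cut (ring A). C12 is already on C11 as a formyl carbon and C13 arrives as the CH2Br carbon of 20, so the acyl chain can only end up on C13. Direct condensation of a bromomethyl ketone with the N-deprotected cyclic imine was rejected: such imines are expected to be alkylated on nitrogen first, which would place the chain on C12, and a ketone on a lactone-bearing carbon would make C14 epimerisable. Ring A and six carbons are removed, and 20 is bought. The step needs N- over O-alkylation and aldol closure onto C12.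

**19 from 17.** C11–C12 and the N21–carbamate bond are cut. C11 is the nucleophilic β-carbon of the enecarbamate left by the cycloaddition, so a one-carbon electrophile goes there only. The step must keep C23 intact; the carbamate is therefore removed only after the double bond is held by conjugation with the formyl group.

**17 from 15.** O5–C6 and C4–H are cut. A cis hydroxy ester closes by itself, so the ester arm needs no change of oxidation level. Ring D is removed. Hydride must come from the face opposite the C10 chain, before the ketone enolises toward C10.

**15 from 13.** C4=O is traced to C4–NO2, the activating group of the dienophile. The conversion must tolerate the enecarbamate, which rules out oxidative conditions.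

**13 from 7 and 12.** C23–C3 and C4–C10 are cut. This removes ring C and four stereocentres and leads to two achiral fragments. The forward step must control regiochemistry, endo approach and the absolute sense.

**7 from 4 and 6; 6 from 5; 4 from 2 from 1.** C22–C11 is cut as an sp2–sp2 coupling, and the E geometry of C10=C11 comes from alkyne hydroboration. The ester arm is kept because it lets ring D close directly. Its weakness is the C8 methylene of 7, which is allylic and α to the ester. This is met by base-free hydroboration, a mild coupling and a neutral cycloaddition catalyst.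

**12 from 10, from 8 and 9.** C3=C4 is cut (nitroaldol, then dehydration).

## Other disconnections considered

**Alternative 1:** The cut is N21–C22 and C23–C24. In the forward step, irradiation of maleimide A1 (ring C alkene C22=C23 with lactone D, tethered from C11 through C12–C13 to the imide nitrogen) makes the imide C–N bond add across the alkene. This gives the pyrrolidine-fused azepinedione A2.
- In its favour: two rings and two bonds form in one reagent-free, substrate-controlled step, and the tether forces N21 and C24 onto the same face.
- Against it here: A2 has sp3 C11 and C22 (two stereocentres the pyrrole does not keep), carbonyl groups at C24 and C27 and a C25=C26 alkene that must all go to CH2, and a pyrrolidine that must be dehydrogenated next to two lactones. C13 is bare, so ring E still needs an acylation and reduction sequence. A1 already holds C3, C4, C8 and C10, so the ring C problem is only moved into the synthesis of A1.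
- Comparison: on rings and bonds formed per key step the alternative is the better. On oxidation level the chosen plan is better, since its cycloaddition leaves C11=C22 as the pyrrole needs it. Mechanistically the photoreaction needs dilute or flow conditions and competes with [2+2] at the maleimide alkene, while the thermal [4+2] needs outside control of the absolute sense; for C23 both rely on substrate bias and are equal. In step economy the alternative is expected to be longer after its key step.

**Alternative 2:** The cut is C8–C10. In the forward step, the dirhodium carboxamidate Rh2(5S-MEPY)4 decomposes diazoacetate A3 (C10 a CH2 group, C13 a methyl ester). The carbenoid carbon C8 inserts into the C10–H bond cis to the ester oxygen and gives lactone A4.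
- In its favour: the tether guarantees the cis fusion, the pyrrolylic C–H bond is activated, and C10 is created late with no ketone at C4 beside it. On the safety of C10 the alternative is better than the chosen plan, which passes through a C4 ketone.
- Against it here: A3 must already contain the pyrrole and C3, C4 and C23, which the key step does nothing to build. The electrophilic carbenoid can attack the pyrrole at C12, insert into C3–H or dimerise. A diazo compound must be handled. After the step, the C8 methyl group is still missing (the same two steps as in the chosen plan, so equal on that point), and the C13 ester must become ring E beside lactone D.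
- Comparison: the alternative forms one ring, one bond and one stereocentre; the chosen key step forms one ring, two bonds and four stereocentres. Catalyst control of the insertion is at least equal in reliability to the endo control of the cycloaddition. Overall step economy is worse, because the ring C triad needs a separate construction.

**Alternative 3:** The cut is C22–C23. In the forward step, Sc(OTf)3 ionises the allylic alcohol of the eleven-membered pyrrolophane A5 at C23. The allyl cation is captured across the ring by pyrrole carbon C22, closing rings B and C and giving A6.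
- In its favour: one bond closes two rings, the Lewis acid is catalytic, and the pyrrole is present from the start. On the last point the alternative is better, since no annulation of ring A is needed.
- Against it here: A5 costs a macrocyclisation. The cation can also be captured at C25, which closes a five-membered ring through N21, C27 and C26. The C23 configuration depends on the conformation of the macrocycle. A6 still lacks ring E and has C24=C25 to reduce. C3, C4, C8 and C10 must be set before a ring holds them.
- Comparison: for C23 both plans rely on the preference for trans C23/C3 and are equal. The alternative avoids the nitro-to-ketone step and is better there. It is worse in regiochemical risk and in the steps needed to reach A5 and to add ring E.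

Key step: step 7

**Assumption.** 5 and 20 are bought. The (1R,2S)-thiourea is written for step 7; the antipode that gives 13 rather than its mirror image is the one to use.

## Route

Step 1
Reactants: 1 ε-caprolactam
Product: 2 tert-butyl 2-oxoazepane-1-carboxylate
Conditions: Boc2O, DMAP (cat.), Et3N, CH2Cl2, rt
Reagents that add atoms: di-tert-butyl dicarbonate, CC(C)(C)OC(=O)OC(=O)OC(C)(C)C
Why: N-Acylation of the lactam under nucleophilic catalysis; the carbamate acidifies the lactam α-CH2 (the future C23) and later moderates the enamine nitrogen of the diene.

Step 2
Reactants: 2 tert-butyl 2-oxoazepane-1-carboxylate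
Product: 4 tert-butyl 7-{[(trifluoromethyl)sulfonyl]oxy}-2,3,4,5-tetrahydro-1H-azepine-1-carboxylate, via potassium lactam enolate 3 (not isolated)
Conditions: KN(SiMe3)2, THF, −78 °C; then PhNTf2, −78 → 0 °C
Reagents that add atoms: N-phenylbis(trifluoromethanesulfonimide), O=S(=O)(N(c1ccccc1)S(=O)(=O)C(F)(F)F)C(F)(F)F
Why: Kinetic enolisation of the imide-like lactam and O-triflation (enol triflate formation) give the ketene aminal triflate, a standard coupling electrophile; it is filtered through base-washed silica and used soon.

Step 3
Reactants: 5 methyl but-3-ynoate
Product: 6 methyl (3E)-4-(4,4,5,5-tetramethyl-1,3,2-dioxaborolan-2-yl)but-3-enoate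
Conditions: pinacolborane, Cy2BH (5 mol%), neat, 0 °C → rt
Reagents that add atoms: pinacolborane, B1OC(C)(C)C(C)(C)O1
Why: Dicyclohexylborane-catalysed hydroboration of a terminal alkyne adds H and B syn and anti-Markovnikov, so only the (E)-1-alkenylboronate is expected; no base is present, which avoids isomerisation of 5 to the allenoate.

Step 4
Reactants: 4 lactam-derived vinyl triflate; 6 (E)-alkenylboronate
Product: 7 tert-butyl 7-[(1E)-4-methoxy-4-oxobut-1-en-1-yl]-2,3,4,5-tetrahydro-1H-azepine-1-carboxylate
Conditions: Pd(PPh3)4 (5 mol%), aq. K3PO4 (2 M), THF, 25 °C
Reagents that add atoms: none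
Why: Suzuki–Miyaura coupling of a lactam-derived vinyl triflate with an (E)-alkenylboronate forms C22–C11 with retention of both alkene geometries. Mild phosphate at room temperature is chosen because the C8 methylene of 7 is allylic and α to the ester, and stronger base or acid would move C10=C11 toward the vinylogous carbamate; 7 is used without storage.

Step 5
Reactants: 8 propanal; 9 nitromethane
Product: 10 1-nitrobutan-2-ol (racemic)
Conditions: KOtBu (5 mol%), THF/t-BuOH, 0 °C → rt
Reagents that add atoms: none
Why: Base-catalysed Henry (nitroaldol) addition; excess 9 is removed before the dehydration so that no nitronate is left to add to 12.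

Step 6
Reactants: 10 1-nitrobutan-2-ol
Product: 12 (E)-1-nitrobut-1-ene, via 1-nitrobutan-2-yl methanesulfonate 11 (not isolated)
Conditions: MsCl, Et3N, CH2Cl2, −10 → 0 °C
Reagents that add atoms: none
Why: O-Mesylation and E1cB elimination through the nitronate give the conjugated nitroalkene, for which the E isomer is strongly favoured; 12 is volatile and is distilled and used fresh.

Step 7
Reactants: 7 N-Boc 2-amidodiene; 12 (E)-1-nitrobut-1-ene
Product: 13 tert-butyl (5aR,6R,7R,8R)-6-ethyl-8-(2-methoxy-2-oxoethyl)-7-nitro-2,3,4,5,5a,6,7,8-octahydro-1H-1-benzazepine-1-carboxylate (3R,4R,10R,23R in target numbering)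
Conditions: 1-[3,5-bis(trifluoromethyl)phenyl]-3-[(1R,2S)-2-hydroxy-2,3-dihydro-1H-inden-1-yl]thiourea (20 mol%), 4 Å MS, PhMe, −20 °C → rt
Reagents that add atoms: none
Why: Proposed new method: a chiral hydrogen-bond donor has not been used to make the [4+2] reaction of a tertiary 2-amidodiene with a nitroalkene enantioselective; the closest known reaction types are the thermal Diels–Alder reactions of lactam-derived 2-amidodienes with electron-poor alkenes, the cycloadditions of 2-aminodienes with nitroalkenes and hydrogen-bond-donor-catalysed Diels–Alder reactions of nitroalkenes with other dienes. The thiourea binds both nitro oxygens and lowers the LUMO of 12, while N21 on C22 raises the HOMO of 7 and makes C23 its nucleophilic end, so C23–C3 (to the β-carbon of 12) forms ahead of C10–C4 in a concerted asynchronous or Michael–Mannich process, which fixes the regiochemistry. Ring C closes in the [4+2] mode (in the stepwise limit a six-membered closure of the nitronate carbon C4 onto the C10 end of the conjugated N-acyliminium ion), and the new C11=C22 bond is the future pyrrole edge. C23 and C10: the outward substituents C24 and C8 of the s-cis diene end up cis because both new bonds form on one face of the diene. C3 and C4: the E geometry of 12 gives ethyl trans to nitro, and the endo position of the nitro group (under C22–N21, the gauche donor–acceptor arrangement) places it cis to C24 and C8; C4 is in any case reset in step 9. Absolute sense: the thiourea–nitro complex, held further by a hydrogen bond from the indanol OH to the carbamate carbonyl of 7, should expose one face of 12. The step needs periselectivity over the hetero-[4+2] reaction of the nitroalkene, which the absence of Lewis acid and the stability of the carbocycle should secure. It also needs endo over exo approach and a neutral medium, which the non-basic catalyst provides, so that C10=C11 does not move before the reaction.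

Step 8
Reactants: 13 nitro enecarbamate
Product: 15 tert-butyl (5aR,6R,8R)-6-ethyl-8-(2-methoxy-2-oxoethyl)-7-oxo-2,3,4,5,5a,6,7,8-octahydro-1H-1-benzazepine-1-carboxylate, via sodium nitronate 14 (not isolated)
Conditions: NaOMe, MeOH, 0 °C; then aq. TiCl3, NH4OAc (pH 5–6), THF/H2O, 0 °C → rt
Reagents that add atoms: water, O
Why: Nef reaction in its reductive titanium form (McMurry): trivalent titanium reduces the nitronate to the oxime and the imine, which hydrolyses to the C4 ketone at pH 5–6. Ozone, dioxirane or permanganate variants are avoided because they would attack the enecarbamate C11=C22; the buffer and immediate use of 15 limit enecarbamate hydrolysis and enolisation toward C10.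

Step 9
Reactants: 15 C4 ketone
Product: 17 N-Boc lactone enecarbamate (rings B–D; C11=C22; cis-fused lactone D; centres C3 C4 C10 C23 as in 29), via cis hydroxy ester 16 (not isolated)
Conditions: NaBH4, CeCl3·7H2O, MeOH, −78 → −20 °C; then DBU (cat.), PhMe, 50 °C
Reagents that add atoms: none
Why: Luche-type borohydride reduction: with C24 and ethyl equatorial the C10 chain is pseudoaxial, so hydride should add to C4 from the opposite face (axial attack) and give the equatorial alcohol cis to that chain. Only this cis hydroxy ester can close to the γ-lactone by base-catalysed transesterification, which fixes and purifies the C4 configuration; the cold cerium conditions reduce the β,γ-unsaturated ketone before it can enolise.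

Step 10
Reactants: 17 N-Boc lactone enecarbamate
Product: 19 NH vinylogous formamide (N21–H; C22=C11–C12H=O; lactone D), via N-Boc formyl enecarbamate 18 (not isolated)
Conditions: POCl3, DMF, CH2Cl2, 0 °C → rt; aq. NaOAc; then TFA, CH2Cl2, 0 °C
Reagents that add atoms: N,N-dimethylformamide, CN(C)C=O; water, O
Why: Vilsmeier–Haack formylation at C11, the nucleophilic β-carbon of the enecarbamate, then hydrolysis of the iminium salt and acidolysis of the Boc group, which is labile on a vinylogous formamide nitrogen. The push–pull unit N21–C22=C11–C12=O keeps the double bond away from C23 and holds NH and CHO cis on the ring alkene, as the annulation needs.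

Step 11
Reactants: 19 NH vinylogous formamide; 20 methyl 5-bromo-4-oxopentanoate
Product: 22 2-acylpyrrole (rings A–D; C13–C14(=O)–CH2CH2CO2Me), via N-alkylated keto aldehyde 21 (not isolated)
Conditions: K2CO3, DMF, rt → 70 °C
Reagents that add atoms: none
Why: N-Alkylation of the vinylogous formamide by the α-bromoketone, then intramolecular aldol (Knoevenagel-type) condensation of the N–CH2–C=O carbon C13 onto the C12 aldehyde and dehydration to the aromatic pyrrole, a known way from enaminones to 2-acylpyrroles. C-Alkylation is blocked because C11 is fully substituted, and the five-membered closure onto C12 should outrun condensations of the chain on itself.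

Step 12
Reactants: 22 2-acylpyrrole keto ester
Product: 24 bis-lactone without C9 and C17 (14S; other centres as in 29), via hydroxy ester 23 (not isolated)
Conditions: RuCl[(S,S)-TsDPEN](p-cymene) (2 mol%), HCO2Na, H2O/MeOH, 40 °C; then DBU (cat.), PhMe, 50 °C
Reagents that add atoms: none
Why: Noyori–Ikariya asymmetric transfer hydrogenation of an aryl-type ketone: the (S,S)-TsDPEN ruthenium hydride is expected to give the (S)-carbinol, as with other aryl alkyl ketones, so the catalyst sets C14. The near-neutral formate medium and base-catalysed lactonisation (retention at C14) avoid acid, which would ionise the pyrrolylic C14–O bond.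

Step 13
Reactants: 24 bis-lactone
Product: 28 bis(α-methylene) bis-lactone (C8=C9 and C16=C17), via dilithium bis-enolate 25 (not isolated), via bis-Mannich base 26 (not isolated), via bis-ammonium diiodide 27 (not isolated)
Conditions: LiN(iPr)2 (2.3 equiv), THF, −78 °C; Me2N=CH2+ I− (2.2 equiv), −78 → −20 °C; then MeI, MeOH, rt; then aq. NaHCO3, CH2Cl2, rt
Reagents that add atoms: N,N-dimethylmethyleneiminium iodide (Eschenmoser's salt), C=[N+](C)C.[I-]
Why: Double α-methylenation by the Eschenmoser route: Mannich reaction of both lactone enolates, N-methylation and E1cB loss of trimethylamine with bicarbonate. The configurations at C8 and C16 in 26 and 27 do not matter; the iminium salt is kept cold and in slight excess only, so that the enolates consume it and C12 of the pyrrole does not.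

Step 14
Reactants: 28 bis(α-methylene) bis-lactone
Product: 29 target (3R,4S,8R,10R,14S,16S,23R)
Conditions: H2 (1 atm), RhCl(PPh3)3 (10 mol%), PhH/EtOH, rt
Reagents that add atoms: none
Why: Homogeneous hydrogenation with Wilkinson's catalyst reduces the two 1,1-disubstituted alkenes without touching the pyrrole, cleaving C14–O20 or shifting the alkenes into the rings. H2 should add to C8 from the convex face of the cis-fused C/D bicycle (H-8 cis to H-10, methyl concave) and to C16 from the face of ring E opposite the pyrrolyl group (methyl cis to it), which are the configurations of 29.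

## Compound list

1 | ε-caprolactam (azepan-2-one) | O=C1CCCCCN1 | starting material
2 | tert-butyl 2-oxoazepane-1-carboxylate | CC(C)(C)OC(=O)N1CCCCCC1=O | intermediate
3 | potassium enolate of 2 (not isolated) | CC(C)(C)OC(=O)N1CCCCC=C1[O-].[K+] | intermediate
4 | tert-butyl 7-{[(trifluoromethyl)sulfonyl]oxy}-2,3,4,5-tetrahydro-1H-azepine-1-carboxylate | CC(C)(C)OC(=O)N1CCCCC=C1OS(=O)(=O)C(F)(F)F | intermediate
5 | methyl but-3-ynoate | C#CCC(=O)OC | starting material
6 | methyl (3E)-4-(4,4,5,5-tetramethyl-1,3,2-dioxaborolan-2-yl)but-3-enoate | COC(=O)C/C=C/B1OC(C)(C)C(C)(C)O1 | intermediate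
7 | tert-butyl 7-[(1E)-4-methoxy-4-oxobut-1-en-1-yl]-2,3,4,5-tetrahydro-1H-azepine-1-carboxylate (2-amidodiene C23=C22–C11=C10) | COC(=O)C/C=C/C1=CCCCCN1C(=O)OC(C)(C)C | intermediate
8 | propanal | CCC=O | starting material
9 | nitromethane | C[N+](=O)[O-] | starting material
10 | 1-nitrobutan-2-ol (racemic) | CCC(O)C[N+](=O)[O-] | intermediate
11 | 1-nitrobutan-2-yl methanesulfonate (racemic; not isolated) | CCC(OS(C)(=O)=O)C[N+](=O)[O-] | intermediate
12 | (E)-1-nitrobut-1-ene | CC/C=C/[N+](=O)[O-] | intermediate
13 | tert-butyl (5aR,6R,7R,8R)-6-ethyl-8-(2-methoxy-2-oxoethyl)-7-nitro-2,3,4,5,5a,6,7,8-octahydro-1H-1-benzazepine-1-carboxylate (ethyl trans to nitro; nitro, CH2CO2Me and C24 cis) | CC[C@H]1[C@H]([N+](=O)[O-])[C@H](CC(=O)OC)C=C2N(C(=O)OC(C)(C)C)CCCC[C@H]12 | intermediate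
14 | sodium nitronate of 13 (C4=NO2Na; 3R,10R,23R; not isolated) | CC[C@H]1C(=[N+]([O-])[O-])[C@H](CC(=O)OC)C=C2N(C(=O)OC(C)(C)C)CCCC[C@H]12.[Na+] | intermediate
15 | tert-butyl (5aR,6R,8R)-6-ethyl-8-(2-methoxy-2-oxoethyl)-7-oxo-2,3,4,5,5a,6,7,8-octahydro-1H-1-benzazepine-1-carboxylate | CC[C@H]1C(=O)[C@H](CC(=O)OC)C=C2N(C(=O)OC(C)(C)C)CCCC[C@H]12 | intermediate
16 | tert-butyl (5aR,6R,7R,8R)-6-ethyl-7-hydroxy-8-(2-methoxy-2-oxoethyl)-2,3,4,5,5a,6,7,8-octahydro-1H-1-benzazepine-1-carboxylate (OH cis to CH2CO2Me, trans to ethyl; not isolated) | CC[C@H]1[C@H](O)[C@H](CC(=O)OC)C=C2N(C(=O)OC(C)(C)C)CCCC[C@H]12 | intermediate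
17 | N-Boc lactone enecarbamate: rings B, C, D; C11=C22; γ-lactone cis-fused at C4–C10 (O5 and C8 on one face, ethyl on the other, H-23 trans to H-3; 23R) | CC[C@H]1[C@@H]2OC(=O)C[C@@H]2C=C2N(C(=O)OC(C)(C)C)CCCC[C@H]12 | intermediate
18 | 11-formyl derivative of 17 (N-Boc; C12 aldehyde on C11; not isolated) | CC[C@H]1[C@@H]2OC(=O)C[C@@H]2C(C=O)=C2N(C(=O)OC(C)(C)C)CCCC[C@H]12 | intermediate
19 | NH vinylogous formamide: N21–H, C22=C11–C12H=O, lactone D as in 17 | CC[C@H]1[C@@H]2OC(=O)C[C@@H]2C(C=O)=C2NCCCC[C@H]12 | intermediate
20 | methyl 5-bromo-4-oxopentanoate | COC(=O)CCC(=O)CBr | starting material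
21 | N21-(5-methoxy-2,5-dioxopentyl) derivative of 19 (not isolated) | CC[C@H]1[C@@H]2OC(=O)C[C@@H]2C(C=O)=C2N(CC(=O)CCC(=O)OC)CCCC[C@H]12 | intermediate
22 | 2-acylpyrrole: rings A–D; C13 bears C14(=O)–C15H2–C16H2–C18O2Me; ring C and D centres as in 29 | CC[C@H]1[C@@H]2OC(=O)C[C@@H]2c2cc(C(=O)CCC(=O)OC)n3c2[C@@H]1CCCC3 | intermediate
23 | (14S)-hydroxy ester from 22 (not isolated) | CC[C@H]1[C@@H]2OC(=O)C[C@@H]2c2cc([C@@H](O)CCC(=O)OC)n3c2[C@@H]1CCCC3 | intermediate
24 | bis-lactone without C9 and C17 (14S; ring C and D centres as in 29) | CC[C@H]1[C@@H]2OC(=O)C[C@@H]2c2cc([C@@H]3CCC(=O)O3)n3c2[C@@H]1CCCC3 | intermediate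
25 | dilithium bis-enolate of 24 (enolates at C8 and C16; not isolated) | CC[C@H]1[C@@H]2OC([O-])=C[C@@H]2c2cc([C@@H]3CC=C([O-])O3)n3c2[C@@H]1CCCC3.[Li+].[Li+] | intermediate
26 | 8,16-bis(dimethylaminomethyl) bis-lactone (C8 and C16 mixtures; not isolated) | CC[C@H]1[C@@H]2OC(=O)C(CN(C)C)[C@@H]2c2cc([C@@H]3CC(CN(C)C)C(=O)O3)n3c2[C@@H]1CCCC3 | intermediate
27 | 8,16-bis(trimethylammoniomethyl) bis-lactone diiodide (not isolated) | CC[C@H]1[C@@H]2OC(=O)C(C[N+](C)(C)C)[C@@H]2c2cc([C@@H]3CC(C[N+](C)(C)C)C(=O)O3)n3c2[C@@H]1CCCC3.[I-].[I-] | intermediate
28 | 8,16-bis(methylene) bis-lactone (C8=C9, C16=C17; 14S) | CC[C@H]1[C@@H]2OC(=O)C(=C)[C@@H]2c2cc([C@@H]3CC(=C)C(=O)O3)n3c2[C@@H]1CCCC3 | intermediate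
29 | target, (3R,4S,8R,10R,14S,16S,23R) | CC[C@H]1[C@@H]2OC(=O)[C@H](C)[C@@H]2c2cc([C@@H]3C[C@H](C)C(=O)O3)n3c2[C@@H]1CCCC3 | target

## Step count and least certain steps

Total: 14 steps. Longest linear sequence: 11 steps (1, 2, 4, 7, 8, 9, 10, 11, 12, 13, 14) from 1.

**Step 7 (key step, proposed new method).** The most likely failure is weak enantiofacial discrimination, because the catalyst holds 12 through the nitro group only and an uncatalysed background reaction may compete. Exo approach or hetero-[4+2] reaction of the nitroalkene are lesser risks. Fallback: 7 and 12 are heated without catalyst (PhMe, 60 °C), a known thermal Diels–Alder type that gives 13 together with an equal amount of its enantiomer F1. The two are separated by preparative chromatography on a chiral stationary phase, and the route continues from 13.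

**Step 8.** The aqueous titanium medium may open the acid-labile enecarbamate (and with it ring B), and the β,γ-unsaturated ketone may enolise toward C10. Fallback: the order is changed so that the Nef reaction meets an acid-stable vinylogous formamide. Starting from 13, Vilsmeier formylation gives the N-Boc formyl nitro enecarbamate F2 (not isolated), and TFA gives the nitro vinylogous formamide F3. NaOMe gives its sodium nitronate F4 (not isolated), and aqueous TiCl3 gives the keto vinylogous formamide F5. NaBH4/CeCl3·7H2O gives the cis hydroxy ester F6 (not isolated), which lactonises to 19, where the route is rejoined.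

**Step 11.** O-Alkylation of the vinylogous formamide, self-condensation of 20, or attack of the C13 carbanion on its own ester may compete with ring closure. Fallback: from 19, tert-butyl bromoacetate and K2CO3 give the N-alkylated glycinate F7 (not isolated), which closes to the tert-butyl pyrrole-13-carboxylate F8. TFA gives the pyrrole-13-carboxylic acid F9 (not isolated), which loses CO2 to the C13-unsubstituted pyrrole F10. Friedel–Crafts acylation at the only free α-position with methyl 4-chloro-4-oxobutanoate (ZnCl2, CH2Cl2) gives 22.

**Step 12.** Hydride transfer to the vinylogous-amide-like ketone may be slow, and the pyrrolylic carbinol may ionise, which would erode C14 or lead to over-reduction. Fallback: from 22, NaBH4/CeCl3·7H2O without reagent control gives 23 together with its C14-epimeric hydroxy ester F11 (not isolated). After lactonisation, 24 is separated by chromatography from the 14-epi bis-lactone F12, and the route continues from 24.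

**Step 13.** The iminium salt may aminomethylate C12, the double reaction may stop halfway, or base may move the C8=C9 bond to C8=C10 in conjugation with the pyrrole, which would erase C10. Fallback: the methylene lactones are avoided. From 24, LiN(iPr)2 and MeI give the 8,16-dimethyl bis-lactone F13 as a mixture of C8 and C16 epimers. A second double enolisation gives the dilithium bis-enolate F14 (not isolated). Kinetic protonation with a hindered phenol at −78 °C, from the convex face of ring D and from the face of ring E opposite C13, gives 29 directly.

**Step 14.** The likely problem is poor facial selectivity at C16, which is controlled only by the C14 substituent across ring E; migration of the C8 alkene on the metal is a lesser risk. Fallback: from 28, reagent-controlled hydrogenation with Ru(OAc)2[(R)-BINAP] or its antipode (a known asymmetric hydrogenation of α-methylene-γ-butyrolactones), chosen to match C16, gives 29; the strong convex bias at C8 is expected to persist.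

## Further compounds

F1 | step 7 | enantiomer of 13 | CC[C@@H]1[C@@H]([N+](=O)[O-])[C@@H](CC(=O)OC)C=C2N(C(=O)OC(C)(C)C)CCCC[C@@H]12
F2 | step 8 | 11-formyl derivative of 13 (N-Boc; not isolated) | CC[C@H]1[C@H]([N+](=O)[O-])[C@H](CC(=O)OC)C(C=O)=C2N(C(=O)OC(C)(C)C)CCCC[C@H]12
F3 | step 8 | nitro NH vinylogous formamide (N21–H, C22=C11–CHO, C4 nitro, C10 CH2CO2Me) | CC[C@H]1[C@H]([N+](=O)[O-])[C@H](CC(=O)OC)C(C=O)=C2NCCCC[C@H]12
F4 | step 8 | sodium nitronate of F3 (not isolated) | CC[C@H]1C(=[N+]([O-])[O-])[C@H](CC(=O)OC)C(C=O)=C2NCCCC[C@H]12.[Na+]
F5 | step 8 | C4 keto NH vinylogous formamide | CC[C@H]1C(=O)[C@H](CC(=O)OC)C(C=O)=C2NCCCC[C@H]12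
F6 | step 8 | cis C4 hydroxy ester of the vinylogous formamide (not isolated) | CC[C@H]1[C@H](O)[C@H](CC(=O)OC)C(C=O)=C2NCCCC[C@H]12
F7 | step 11 | N21-(2-tert-butoxy-2-oxoethyl) derivative of 19 (not isolated) | CC[C@H]1[C@@H]2OC(=O)C[C@@H]2C(C=O)=C2N(CC(=O)OC(C)(C)C)CCCC[C@H]12
F8 | step 11 | tert-butyl pyrrole-13-carboxylate with rings A–D | CC[C@H]1[C@@H]2OC(=O)C[C@@H]2c2cc(C(=O)OC(C)(C)C)n3c2[C@@H]1CCCC3
F9 | step 11 | pyrrole-13-carboxylic acid with rings A–D (not isolated) | CC[C@H]1[C@@H]2OC(=O)C[C@@H]2c2cc(C(=O)O)n3c2[C@@H]1CCCC3
F10 | step 11 | C13-unsubstituted pyrrole lactone (rings A–D) | CC[C@H]1[C@@H]2OC(=O)C[C@@H]2c2ccn3c2[C@@H]1CCCC3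
F11 | step 12 | (14R)-hydroxy ester, C14 epimer of 23 (not isolated) | CC[C@H]1[C@@H]2OC(=O)C[C@@H]2c2cc([C@H](O)CCC(=O)OC)n3c2[C@@H]1CCCC3
F12 | step 12 | 14-epi-24 | CC[C@H]1[C@@H]2OC(=O)C[C@@H]2c2cc([C@H]3CCC(=O)O3)n3c2[C@@H]1CCCC3
F13 | step 13 | 8,16-dimethyl bis-lactone, mixture of C8 and C16 epimers | CC[C@H]1[C@@H]2OC(=O)C(C)[C@@H]2c2cc([C@@H]3CC(C)C(=O)O3)n3c2[C@@H]1CCCC3
F14 | step 13 | dilithium bis-enolate of F13 (not isolated) | CC[C@H]1[C@@H]2OC([O-])=C(C)[C@@H]2c2cc([C@@H]3CC(C)=C([O-])O3)n3c2[C@@H]1CCCC3.[Li+].[Li+]
F0 | step 14 | none | none
A1 | alternative 1 | maleimide photoprecursor: ring C alkene C22=C23 with lactone D and a C12–C13 tether from C11 to the imide nitrogen | CC[C@H]1[C@@H]2OC(=O)[C@H](C)[C@@H]2[C@H](CCN2C(=O)C=CC2=O)C=C1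
A2 | alternative 1 | pyrrolidine-fused azepinedione with lactone D | CC[C@H]1[C@@H]2OC(=O)[C@H](C)[C@@H]2[C@@H]2CCN3[C@@H]2[C@@H]1C(=O)C=CC3=O
A3 | alternative 2 | C4 diazoacetate of the pyrrolo-azepine tricycle (C10 = CH2; C13 methyl ester) | CC[C@H]1[C@H](OC(=O)C=[N+]=[N-])Cc2cc(C(=O)OC)n3c2[C@@H]1CCCC3
A4 | alternative 2 | tetracyclic lactone without the C8 methyl group, C13 methyl ester | CC[C@H]1[C@@H]2OC(=O)C[C@@H]2c2cc(C(=O)OC)n3c2[C@@H]1CCCC3
A5 | alternative 3 | eleven-membered pyrrolophane allylic alcohol (C23–OH, configuration not defined; C24=C25 Z; lactone D in place) | CC[C@H]1[C@@H]2OC(=O)[C@H](C)[C@@H]2c2ccn(c2)CC/C=C\C1O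
A6 | alternative 3 | tetracyclic pyrrole lactone with a C24=C25 alkene in ring B | CC[C@H]1[C@@H]2OC(=O)[C@H](C)[C@@H]2c2ccn3c2[C@@H]1C=CCC3
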